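**Retrosynthetic overview**
1. The target comes from the (2S)-5,7-dihydroxy-6-geranylflavanone by methylating only the 7-OH. The chelated 5-OH needs no protection.
2. Rings C and A are cut together, at O1–C8a (enol-ether C–O) and C4a–C5 (acyl C–C). This gives an acyclic tert-butyl (9S)-9-aryl-9-hydroxy-2-geranyl-3,5,7-trioxononanoate, in which the C2–O1 bond and its configuration already exist.
3. The chain is cut at C4–C4a into the terminal carbanion of tert-butyl 2-geranyl-3,5-dioxohexanoate and ethyl (S)-3-aryl-3-hydroxypropanoate.
4. The dioxo ester comes from tert-butyl acetoacetate, geranyl bromide and an acetyl Weinreb amide. The hydroxy ester comes from asymmetric transfer hydrogenation of the commercial aroylacetate.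
5. Ring order: ring B is bought. Ring C closes first (40 °C) and ring A second (110 °C) in the same flask.

Assumption: the geranyl-bearing sp3 carbon of the keto esters is carried as an epimer mixture (it becomes aromatic C6), and commercial geranyl bromide is the ≥95 % E isomer.

**Step 1**
Reactants: 1 tert-butyl acetoacetate; 2 geranyl bromide
Product: 4 tert-butyl 2-geranylacetoacetate [tert-butyl (4E)-2-acetyl-5,9-dimethyldeca-4,8-dienoate; racemic], via sodium enolate 3 (not isolated)
Conditions: NaH (1.0 equiv), THF, 0 °C; 2 (0.9 equiv), 0 °C → rt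
Reagents that add atoms: geranyl bromide (2), BrC/C=C(\C)CCC=C(C)C
Why: Acetoacetic ester alkylation, in which the soft enolate displaces the primary allylic bromide by SN2 at the alpha carbon and leaves the E-alkene untouched; the new centre is racemic and is erased on aromatisation.

**Step 2**
Reactants: 4 tert-butyl 2-geranylacetoacetate; 5 N-methoxy-N-methylacetamide
Product: 7 tert-butyl 2-[(2E)-3,7-dimethylocta-2,6-dien-1-yl]-3,5-dioxohexanoate (racemic; largely enolised), via dilithio dianion 6 (not isolated)
Conditions: LiN(i-Pr)2 (LDA, commercial solution, 2.2 equiv), THF, −78 → 0 °C; 5 (1.1 equiv), −78 → 0 °C; AcOH quench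
Reagents that add atoms: N-methoxy-N-methylacetamide (5), CC(=O)N(C)OC
Why: Weiler dianion acylation, in which the last-formed gamma carbanion attacks the Weinreb amide and the chelated tetrahedral adduct survives until the quench, so there is neither over-addition nor proton loss to the product.

**Step 3**
Reactants: 8 ethyl 3-(3,4-dimethoxyphenyl)-3-oxopropanoate
Product: 9 ethyl (3S)-3-(3,4-dimethoxyphenyl)-3-hydroxypropanoate
Conditions: RuCl(p-cymene)[(S,S)-TsDPEN] (0.5 mol %), HCO2H/Et3N (5:2), 30 °C
Reagents that add atoms: none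
Why: Noyori–Ikariya asymmetric transfer hydrogenation, in which the (S,S)-catalyst delivers hydride to the aryl ketone in the same sense as acetophenone → (S)-1-phenylethanol, irreversibly with formate; this sets the only stereocentre of the target as S.

**Step 4**
Reactants: 7 tert-butyl 2-geranyl-3,5-dioxohexanoate; 9 ethyl (3S)-3-(3,4-dimethoxyphenyl)-3-hydroxypropanoate
Product: 11 tert-butyl (9S)-9-(3,4-dimethoxyphenyl)-2-[(2E)-3,7-dimethylocta-2,6-dien-1-yl]-9-hydroxy-3,5,7-trioxononanoate (epimers at C2; keto–enol mixture), via trilithio trianion 10 (not isolated)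
Conditions: 7 (2.2 equiv), LiN(i-Pr)2 (6.7 equiv), THF, −78 → 0 °C; 9 (1.0 equiv), −78 → −20 °C; AcOH, −78 °C; quick cold SiO2 plug to recover excess 7; product used at once
Reagents that add atoms: none
Why: Polyanion Claisen acylation, in which the terminal and most basic carbanion of the beta-tricarbonyl trianion attacks the ester, the free hydroxyl travels as its lithium alkoxide as in statin side-chain Claisen condensations, and the second equivalent of trianion absorbs the acidic product; the C–O stereocentre takes no part.

**Step 5 (key step: rings C and A)**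
Reactants: 11 tert-butyl (9S)-9-aryl-2-geranyl-9-hydroxy-3,5,7-trioxononanoate
Product: 14 (2S)-2-(3,4-dimethoxyphenyl)-6-[(2E)-3,7-dimethylocta-2,6-dien-1-yl]-5,7-dihydroxy-2,3-dihydro-4H-chromen-4-one, via dihydropyranone keto ester 12 (not isolated), via acylketene 13 (not isolated)
Conditions: PPTS (5 mol %), 4 Å MS, PhMe (0.01 M), 40 °C, 3 h; then 110 °C, slow N2 sweep, 3 h
Reagents that add atoms: none
Why: Proposed new method: at 40 °C the chain C9 hydroxyl adds to the only carbonyl it can reach through a six-membered ring (chain C5) and the hemiketal dehydrates to the 2,3-dihydro-4H-pyran-4-one 12 (known acid-catalysed cyclodehydration of delta-hydroxy-beta-diketones), which ties up the C5 oxygen that would otherwise lactonise to a 2-pyranone; at 110 °C the tert-butyl beta-keto ester loses t-BuOH to give acylketene 13 (known thermal acylketene generation), whose enol is a dienylketene that forms C4a–C5 by 6π electrocyclisation (or direct C-acylation of the enol-ether carbon, the only nucleophile within six-ring reach) and tautomerises to the phloroglucinol ring, as in the last stage of the Danheiser benzannulation and in acylketene-based resorcylate aromatisations; the sieves remove water before the ketene appears, the medium is base-free, and the C2–O1 bond from step 3 is never broken, so the S configuration and the 6-geranyl regiochemistry are both fixed by the chain.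

**Step 6**
Reactants: 14 (2S)-5,7-dihydroxy-6-geranyl-3',4'-dimethoxyflavanone; 15 (trimethylsilyl)diazomethane
Product: 16 (2S)-2-(3,4-dimethoxyphenyl)-6-[(2E)-3,7-dimethylocta-2,6-dien-1-yl]-5-hydroxy-7-methoxy-2,3-dihydro-4H-chromen-4-one (target)
Conditions: TMSCHN2 (1.2 equiv), PhMe/MeOH (4:1), 0 °C
Reagents that add atoms: (trimethylsilyl)diazomethane (15), C[Si](C)(C)C=[N+]=[N-]
Why: Chemoselective diazoalkane O-methylation, in which only the acidic, non-chelated 7-OH protonates the reagent while the 5-OH is locked in a hydrogen bond to C4=O, and the base-free medium avoids retro-oxa-Michael racemisation at C2.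

**Compound list**
1 | tert-butyl acetoacetate | CC(=O)CC(=O)OC(C)(C)C | starting material
2 | geranyl bromide | BrC/C=C(\C)CCC=C(C)C | starting material
3 | sodium enolate of 1 (not isolated) | CC([O-])=CC(=O)OC(C)(C)C.[Na+] | intermediate
4 | tert-butyl 2-geranylacetoacetate (racemic) | CC(=O)C(C/C=C(\C)CCC=C(C)C)C(=O)OC(C)(C)C | intermediate
5 | N-methoxy-N-methylacetamide | CC(=O)N(C)OC | starting material
6 | dilithio dianion of 4 (not isolated) | C=C([O-])C(C/C=C(\C)CCC=C(C)C)=C([O-])OC(C)(C)C.[Li+].[Li+] | intermediate
7 | tert-butyl 2-geranyl-3,5-dioxohexanoate (racemic) | CC(=O)CC(=O)C(C/C=C(\C)CCC=C(C)C)C(=O)OC(C)(C)C | intermediate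
8 | ethyl 3-(3,4-dimethoxyphenyl)-3-oxopropanoate | CCOC(=O)CC(=O)c1ccc(OC)c(OC)c1 | starting material
9 | ethyl (3S)-3-(3,4-dimethoxyphenyl)-3-hydroxypropanoate | CCOC(=O)C[C@H](O)c1ccc(OC)c(OC)c1 | intermediate
10 | trilithio trianion of 7 (not isolated) | C=C([O-])C=C([O-])C(C/C=C(\C)CCC=C(C)C)=C([O-])OC(C)(C)C.[Li+].[Li+].[Li+] | intermediate
11 | tert-butyl (9S)-9-(3,4-dimethoxyphenyl)-2-geranyl-9-hydroxy-3,5,7-trioxononanoate (C2 epimers) | CC(C)(C)OC(=O)C(C/C=C(\C)CCC=C(C)C)C(=O)CC(=O)CC(=O)C[C@H](O)c1ccc(OC)c(OC)c1 | intermediate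
12 | tert-butyl 4-[(2S)-2-(3,4-dimethoxyphenyl)-4-oxo-3,4-dihydro-2H-pyran-6-yl]-2-geranyl-3-oxobutanoate (not isolated) | CC(C)(C)OC(=O)C(C/C=C(\C)CCC=C(C)C)C(=O)CC1=CC(=O)C[C@@H](c2ccc(OC)c(OC)c2)O1 | intermediate
13 | alpha-geranyl acylketene derived from 12 (not isolated) | O=C=C(C/C=C(\C)CCC=C(C)C)C(=O)CC1=CC(=O)C[C@@H](c2ccc(OC)c(OC)c2)O1 | intermediate
14 | (2S)-5,7-dihydroxy-6-geranyl-3',4'-dimethoxyflavanone | COc1ccc([C@@H]2CC(=O)c3c(cc(O)c(C/C=C(\C)CCC=C(C)C)c3O)O2)cc1OC | intermediate
15 | (trimethylsilyl)diazomethane | C[Si](C)(C)C=[N+]=[N-] | starting material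
16 | (2S)-6-geranyl-5-hydroxy-7,3',4'-trimethoxyflavanone | COc1ccc([C@@H]2CC(=O)c3c(cc(OC)c(C/C=C(\C)CCC=C(C)C)c3O)O2)cc1OC | target

**Totals:** 6 steps in all. The longest linear sequence is 5 steps (steps 1, 2, 4, 5, 6).

**Steps most likely to fail**

Step 5 (two-ring cascade). The risks are side cyclisations of the triketo ester, capture of 13 by residual water, and partial loss of ee at the electron-rich benzylic C–O bond. The fallback takes the stereocentre out of the cascade and sets it afterwards by catalysis.
- Setting out from 7, its trianion 10 is acylated with methyl 3,3-dimethoxypropanoate to give tert-butyl 2-geranyl-9,9-dimethoxy-3,5,7-trioxononanoate F1.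
- The same PPTS-then-heat protocol closes a 4-pyranone, with the chain C5 enol oxygen attacking the unmasked C9 acetal carbon and two MeOH taken up by the sieves. It then closes ring A to give the achiral 6-geranyl-5,7-dihydroxy-4H-chromen-4-one F2, which tolerates harsher conditions.
- TMSCHN2 gives 6-geranyl-5-hydroxy-7-methoxy-4H-chromen-4-one F3.
- Asymmetric 1,4-addition of 3,4-dimethoxyphenylboronic acid comes back to the route at 16. Conditions are [Rh(OH)(cod)]2 with an electron-poor (S)-configured MeO-BIPHEP-type bisphosphine in toluene/H2O at 20 °C, and the ligand antipode must be confirmed to give 2S.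

Step 4 (trianion acylation with an unprotected hydroxy ester). The risks are alpha-deprotonation of 9, proton shuffling, and the need for sacrificial trianion. The fallback replaces the ester Claisen by a ketone synthesis through a chelated tetrahedral adduct. Setting out from 9, MeNH(OMe)·HCl and i-PrMgCl in THF at −20 °C give (3S)-3-(3,4-dimethoxyphenyl)-3-hydroxy-N-methoxy-N-methylpropanamide F4. Its alkoxide is then treated with only 1.2 equiv of 10. The adduct collapses only on the AcOH quench, and the route is rejoined at 11.

Step 2 (acylation of an alpha-branched acetoacetate dianion). The risks are sluggish second deprotonation and O-acylation. The fallback swaps the acylation for an aldol addition followed by oxidation. Setting out from 4, dianion 6 is added to acetaldehyde at −78 °C to give tert-butyl 2-geranyl-5-hydroxy-3-oxohexanoate F5. Oxidation with Dess–Martin periodinane (CH2Cl2, NaHCO3, 0 °C) then comes back to the route at 7.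

**Further compounds**
F1 | step 5 | tert-butyl 2-geranyl-9,9-dimethoxy-3,5,7-trioxononanoate | COC(OC)CC(=O)CC(=O)CC(=O)C(C/C=C(\C)CCC=C(C)C)C(=O)OC(C)(C)C
F2 | step 5 | 6-geranyl-5,7-dihydroxy-4H-chromen-4-one | O=c1ccoc2cc(O)c(C/C=C(\C)CCC=C(C)C)c(O)c12
F3 | step 5 | 6-geranyl-5-hydroxy-7-methoxy-4H-chromen-4-one | O=c1ccoc2cc(OC)c(C/C=C(\C)CCC=C(C)C)c(O)c12
F4 | step 4 | (3S)-3-(3,4-dimethoxyphenyl)-3-hydroxy-N-methoxy-N-methylpropanamide | CON(C)C(=O)C[C@H](O)c1ccc(OC)c(OC)c1
F5 | step 2 | tert-butyl 2-geranyl-5-hydroxy-3-oxohexanoate (diastereomer mixture) | CC(O)CC(=O)C(C/C=C(\C)CCC=C(C)C)C(=O)OC(C)(C)C
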